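Ring B (C1–O to ring A, C2–H, C3–C5 tribrominated, C6–O to ring C) is disconnected at C1–C2 and C5–C6. Its C2–C5 unit comes from 2,3,4-tribromothiophene 1,1-dioxide; C1 and C6 come from an alkyne that carries the ring-C aryloxy group on C6 and a pinacol boronate on C1 as masked ring-A oxygen. One inverse-demand Diels–Alder/SO2-extrusion step forms both bonds, closes and aromatises ring B and places the hydrogen next to boron, exploiting the contiguous Br3/H pattern beside two adjacent C–O carbons. Boron oxidation, SNAr onto a fluorobenzaldehyde (ring A), Baeyer–Villiger/Dakin oxidation and O-sulfation complete the target.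

Key step: step 6

Assumption: the target has no stereogenic element (no stereocentre, freely rotating diaryl ether axes), so no stereocontrol is needed; it is made as the free hydrogen sulfate, as drawn.

Step 1
Reactants: 1 tetrabromothiophene
Product: 3 2,3,4-tribromothiophene, via 3,4,5-tribromo-2-thienyllithium 2 (not isolated)
Conditions: n-BuLi (1.0 equiv), THF, −78 °C; MeOH, −78 °C → rt
Reagents that add atoms: none
Why: Bromine–lithium exchange with one equivalent of n-BuLi takes place at an α-carbon, where the thienyl anion is best stabilised by sulfur and the neighbouring bromine, and protonation of 2 leaves that α-position as C–H (halogen–metal exchange/protonolysis).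

Step 2
Reactants: 3 2,3,4-tribromothiophene
Product: 5 2,3,4-tribromothiophene 1,1-dioxide, via 2,3,4-tribromothiophene 1-oxide 4 (not isolated)
Conditions: (CF3CO)2O, urea·H2O2, MeCN/CH2Cl2, 0 °C → rt; product kept cold and used at once
Reagents that add atoms: urea–hydrogen peroxide, NC(N)=O.OO (both oxygens are delivered through trifluoroperacetic acid, OOC(=O)C(F)(F)F, formed in the flask with trifluoroacetic anhydride)
Why: Trifluoroperacetic acid is electrophilic enough to oxidise the electron-poor sulfur twice (S-oxidation of a polyhalothiophene to its sulfone), the S-oxide being oxidised on faster than it can dimerise, and halogenated thiophene dioxides with a free ring position are isolable if stored cold.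

Step 3
Reactants: 6 4-bromo-2-iodophenol
Product: 7 4-bromo-1-(ethenyloxy)-2-iodobenzene
Conditions: Cu(OAc)2 (1 equiv), 2,4,6-trivinylcyclotriboroxane·pyridine (0.7 equiv), pyridine, CH2Cl2, air, rt
Reagents that add atoms: 2,4,6-trivinylcyclotriboroxane–pyridine complex, C=CB1OB(C=C)OB(C=C)O1.c1ccncc1
Why: Copper(II)-mediated oxidative O-vinylation of the phenol with the vinylboroxine (Chan–Lam coupling) runs at room temperature, where neither the aryl iodide nor the aryl bromide enters Ullmann-type coupling.

Step 4
Reactants: 7 4-bromo-1-(ethenyloxy)-2-iodobenzene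
Product: 9 4-bromo-1-{[(Z)-2-bromoethenyl]oxy}-2-iodobenzene, via 4-bromo-1-(1,2-dibromoethoxy)-2-iodobenzene 8 (not isolated)
Conditions: Br2 (1.0 equiv), CH2Cl2, −78 °C; i-Pr2NEt (1.5 equiv), −78 → 40 °C
Reagents that add atoms: bromine, BrBr
Why: Electrophilic bromine addition to the enol ether is much faster than bromination of the deactivated ring, and the labile α-bromo ether 8 then loses HBr to the amine (dehydrobromination) to give the β-bromovinyl ether, expected mainly Z, any isomeric bromovinyl ether converging on the same alkyne in step 5.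

Step 5
Reactants: 9 4-bromo-1-{[(Z)-2-bromoethenyl]oxy}-2-iodobenzene
Product: 13 2-[(4-bromo-2-iodophenoxy)ethynyl]-4,4,5,5-tetramethyl-1,3,2-dioxaborolane, via 4-bromo-1-(ethynyloxy)-2-iodobenzene 10 (not isolated), via potassium (4-bromo-2-iodophenoxy)ethynide 11 (not isolated), via potassium alkynyl(isopropoxy)pinacolborate 12 (not isolated)
Conditions: KHMDS (2.2 equiv), THF, −78 → −20 °C; i-PrOBpin, −78 °C; HCl·Et2O, −78 °C → rt; filtered under Ar, used crude
Reagents that add atoms: 2-isopropoxy-4,4,5,5-tetramethyl-1,3,2-dioxaborolane, CC(C)OB1OC(C)(C)C(C)(C)O1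
Why: The silazide removes HBr by anti-elimination (dehydrohalogenation of a β-halovinyl ether to an alkynyl ether) and deprotonates the alkyne, yet it cannot undergo halogen–metal exchange and is too weak to metalate the ring C–H between iodine and bromine, so the acetylide is trapped by the borate ester and the ate complex is collapsed with anhydrous acid (alkynylboronate synthesis by borate trapping).

Step 6
Reactants: 5 2,3,4-tribromothiophene 1,1-dioxide; 13 2-[(4-bromo-2-iodophenoxy)ethynyl]-4,4,5,5-tetramethyl-1,3,2-dioxaborolane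
Product: 15 2-[3,4,5-tribromo-2-(4-bromo-2-iodophenoxy)phenyl]-4,4,5,5-tetramethyl-1,3,2-dioxaborolane, via bicyclic sulfone cycloadduct 14 (not isolated)
Conditions: 5 (2 equiv, added slowly), PhMe, 70 °C, Ar
Reagents that add atoms: none
Why: The LUMO-lowered, non-aromatic diene sulfone 5 and the electron-rich ynol-ether π-bond of 13 combine in an inverse-electron-demand, asynchronous [4+2] cycloaddition to the 7-thiabicyclo[2.2.1]heptadiene 7,7-dioxide 14, which loses SO2 by thermally allowed cheletropic extrusion and aromatises at once. The closest known reaction type is the Diels–Alder/SO2-extrusion benzannulation of halogenated thiophene 1,1-dioxides with alkynes, together with the cycloaddition–extrusion benzannulations of alkynylboronates; the aryloxy/boryl alkyne is a new member of a known dienophile class. Ring B is closed by this intermolecular [4+2] cycloaddition, which forms C1–C2 and C5–C6 in one operation, and no stereocentre remains because both bridgehead centres of 14 become aromatic carbons. The step needs regioselectivity: the boron-bearing carbon, which is the nucleophilic β-carbon of the ynol ether, must bond to the unsubstituted α-carbon of 5, and this is secured by the oxygen polarisation of the alkyne, the lower hindrance of the C–H terminus, the developing negative charge resting on bromine-bearing and α-sulfonyl carbons, and the bulky boronate avoiding the α-bromine. It also needs the cross-cycloaddition to outrun self-dimerisation of 5, which slow addition of excess 5 to a concentrated solution of 13 favours. The ring-C halogens and the C–B bond are spectators under these neutral thermal conditions.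

Step 7
Reactants: 15 2-[3,4,5-tribromo-2-(4-bromo-2-iodophenoxy)phenyl]-4,4,5,5-tetramethyl-1,3,2-dioxaborolane
Product: 16 3,4,5-tribromo-2-(4-bromo-2-iodophenoxy)phenol
Conditions: 30% H2O2, 1 M NaOH, THF, 0 °C → rt; 1 M HCl
Reagents that add atoms: hydrogen peroxide, OO
Why: Hydroperoxide adds to boron and the aryl group migrates from boron to oxygen at the same carbon (oxidative 1,2-boronate rearrangement), which places the hydroxyl on C1 of ring B without touching the aryl halides.

Step 8
Reactants: 16 3,4,5-tribromo-2-(4-bromo-2-iodophenoxy)phenol; 17 3,5-dibromo-2-fluorobenzaldehyde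
Product: 18 3,5-dibromo-2-[3,4,5-tribromo-2-(4-bromo-2-iodophenoxy)phenoxy]benzaldehyde
Conditions: K2CO3, DMF, 60 °C
Reagents that add atoms: none
Why: The phenoxide of 16 displaces the fluoride ortho to the formyl group through a Meisenheimer intermediate (SNAr), fluoride being by far the best leaving group on 17 so that no C–Br bond is attacked.

Step 9
Reactants: 18 3,5-dibromo-2-[3,4,5-tribromo-2-(4-bromo-2-iodophenoxy)phenoxy]benzaldehyde
Product: 20 3,5-dibromo-2-[3,4,5-tribromo-2-(4-bromo-2-iodophenoxy)phenoxy]phenol, via aryl formate 19 (not isolated)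
Conditions: mCPBA, KH2PO4, CH2Cl2, 0 °C → rt; aq. Na2S2O3 wash; Et3N (cat.), MeOH, rt
Reagents that add atoms: 3-chloroperbenzoic acid, OOC(=O)c1cccc(Cl)c1
Why: The peracid adds to the aldehyde and the ortho-aryloxy aryl group migrates in the Criegee intermediate (Baeyer–Villiger/Dakin-type oxidation, well established for ortho-aryloxy benzaldehydes), the formate is removed by methanolysis, and without strong acid the aryl iodide is not oxidised at a competitive rate, any iodine(III) being reduced back in the thiosulfate wash.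

Step 10
Reactants: 20 3,5-dibromo-2-[3,4,5-tribromo-2-(4-bromo-2-iodophenoxy)phenoxy]phenol
Product: 22 3,5-dibromo-2-[3,4,5-tribromo-2-(4-bromo-2-iodophenoxy)phenoxy]phenyl hydrogen sulfate (Bromoiesol B sulfate), via pyridinium aryl sulfate 21 (not isolated)
Conditions: SO3·pyridine (3 equiv), pyridine, 50 °C; Dowex 50W (H+), MeOH/H2O, 0 °C; lyophilise cold
Reagents that add atoms: sulfur trioxide–pyridine complex, [O-]S(=O)(=O)[n+]1ccccc1
Why: Sulfur trioxide is transferred from its pyridine complex to the phenol oxygen (O-sulfation) and cation exchange on the acidic resin at 0 °C replaces pyridinium by a proton, the free acid being kept cold because aryl hydrogen sulfates hydrolyse autocatalytically.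

Compound list
1 | tetrabromothiophene | Brc1sc(Br)c(Br)c1Br | starting material
2 | 3,4,5-tribromo-2-thienyllithium | [Li]c1sc(Br)c(Br)c1Br | intermediate (not isolated)
3 | 2,3,4-tribromothiophene | Brc1csc(Br)c1Br | intermediate
4 | 2,3,4-tribromothiophene 1-oxide (racemic at sulfur) | O=S1C=C(Br)C(Br)=C1Br | intermediate (not isolated)
5 | 2,3,4-tribromothiophene 1,1-dioxide | O=S1(=O)C=C(Br)C(Br)=C1Br | intermediate
6 | 4-bromo-2-iodophenol | Oc1ccc(Br)cc1I | starting material
7 | 4-bromo-1-(ethenyloxy)-2-iodobenzene | C=COc1ccc(Br)cc1I | intermediate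
8 | 4-bromo-1-(1,2-dibromoethoxy)-2-iodobenzene (racemic) | BrCC(Br)Oc1ccc(Br)cc1I | intermediate (not isolated)
9 | 4-bromo-1-{[(Z)-2-bromoethenyl]oxy}-2-iodobenzene (Z isomer shown; any E isomer is carried along) | Br/C=C\Oc1ccc(Br)cc1I | intermediate
10 | 4-bromo-1-(ethynyloxy)-2-iodobenzene | C#COc1ccc(Br)cc1I | intermediate (not isolated)
11 | potassium (4-bromo-2-iodophenoxy)ethynide | [K+].[C-]#COc1ccc(Br)cc1I | intermediate (not isolated)
12 | potassium [(4-bromo-2-iodophenoxy)ethynyl](isopropoxy)(pinacolato)borate | [K+].CC(C)O[B-]1(C#COc2ccc(Br)cc2I)OC(C)(C)C(C)(C)O1 | intermediate (not isolated)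
13 | 2-[(4-bromo-2-iodophenoxy)ethynyl]-4,4,5,5-tetramethyl-1,3,2-dioxaborolane | CC1(C)OB(C#COc2ccc(Br)cc2I)OC1(C)C | intermediate
14 | 1,5,6-tribromo-2-(4-bromo-2-iodophenoxy)-3-(4,4,5,5-tetramethyl-1,3,2-dioxaborolan-2-yl)-7-thiabicyclo[2.2.1]hepta-2,5-diene 7,7-dioxide (racemic) | O=S1(=O)C2(Br)C(Oc3ccc(Br)cc3I)=C(B3OC(C)(C)C(C)(C)O3)C1C(Br)=C2Br | intermediate (not isolated)
15 | 2-[3,4,5-tribromo-2-(4-bromo-2-iodophenoxy)phenyl]-4,4,5,5-tetramethyl-1,3,2-dioxaborolane | CC1(C)OB(c2cc(Br)c(Br)c(Br)c2Oc2ccc(Br)cc2I)OC1(C)C | intermediate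
16 | 3,4,5-tribromo-2-(4-bromo-2-iodophenoxy)phenol | Oc1cc(Br)c(Br)c(Br)c1Oc1ccc(Br)cc1I | intermediate
17 | 3,5-dibromo-2-fluorobenzaldehyde | O=Cc1cc(Br)cc(Br)c1F | starting material
18 | 3,5-dibromo-2-[3,4,5-tribromo-2-(4-bromo-2-iodophenoxy)phenoxy]benzaldehyde | O=Cc1cc(Br)cc(Br)c1Oc1cc(Br)c(Br)c(Br)c1Oc1ccc(Br)cc1I | intermediate
19 | 3,5-dibromo-2-[3,4,5-tribromo-2-(4-bromo-2-iodophenoxy)phenoxy]phenyl formate | O=COc1cc(Br)cc(Br)c1Oc1cc(Br)c(Br)c(Br)c1Oc1ccc(Br)cc1I | intermediate (not isolated)
20 | 3,5-dibromo-2-[3,4,5-tribromo-2-(4-bromo-2-iodophenoxy)phenoxy]phenol | Oc1cc(Br)cc(Br)c1Oc1cc(Br)c(Br)c(Br)c1Oc1ccc(Br)cc1I | intermediate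
21 | pyridinium 3,5-dibromo-2-[3,4,5-tribromo-2-(4-bromo-2-iodophenoxy)phenoxy]phenyl sulfate | [O-]S(=O)(=O)Oc1cc(Br)cc(Br)c1Oc1cc(Br)c(Br)c(Br)c1Oc1ccc(Br)cc1I.c1cc[nH+]cc1 | intermediate (not isolated)
22 | 3,5-dibromo-2-[3,4,5-tribromo-2-(4-bromo-2-iodophenoxy)phenoxy]phenyl hydrogen sulfate (Bromoiesol B sulfate) | O=S(=O)(O)Oc1cc(Br)cc(Br)c1Oc1cc(Br)c(Br)c(Br)c1Oc1ccc(Br)cc1I | target

Total step count: 10.
Longest linear sequence: 8 steps (steps 3–10, from 6 to 22); steps 1–2 form the convergent branch to 5.

Steps most likely to fail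

1. Step 6. The dioxide may consume itself by [4+2] self-dimerisation faster than it meets the alkyne, the two new bonds may form with the opposite orientation, or the push–pull alkyne may degrade on heating. Fallback: ring B is made by aromatic substitution instead of cycloaddition. This bypass sets out from no numbered compound (commercial 2-methoxyphenol and 4-bromo-1-fluoro-2-nitrobenzene are bought in) and comes back to the route at 16. Exhaustive bromination of 2-methoxyphenol (Br2, AcOH) should give 4,5,6-tribromo-2-methoxyphenol F1, whose only free ring position lies next to the methoxy group. SNAr of its phenoxide on 4-bromo-1-fluoro-2-nitrobenzene (K2CO3, DMF, 80 °C) gives 1,2,3-tribromo-4-(4-bromo-2-nitrophenoxy)-5-methoxybenzene F2. Fe/NH4Cl reduction gives 5-bromo-2-(2,3,4-tribromo-6-methoxyphenoxy)aniline F3. Diazotisation (NaNO2, H2SO4/AcOH, 0 °C) gives 5-bromo-2-(2,3,4-tribromo-6-methoxyphenoxy)benzenediazonium hydrogensulfate F4, in which both positions ortho to the ether oxygen on the other ring are blocked so no Pschorr closure can compete. Iodide quench (KI) gives 1,2,3-tribromo-4-(4-bromo-2-iodophenoxy)-5-methoxybenzene F5, and BBr3 (CH2Cl2, −78 → 0 °C) cleaves the methyl ether to 16.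

2. Step 5. The weak amide base may not complete the dehydrobromination, nucleophiles may add across the ynol ether, and the alkynyl C–B bond may be lost by protonolysis or hydrolysis during the acid release and handling. Fallback: silicon replaces boron as the masked oxygen. It sets out from 9 and comes back at 16. After the same elimination, acetylide 11 is trapped with chlorotriethoxysilane to give triethoxy[(4-bromo-2-iodophenoxy)ethynyl]silane F6, a C-silyl ynol ether that needs no acid release and tolerates filtration. It takes the place of 13 in the cycloaddition with 5 and should give, through the triethoxysilyl bicyclic sulfone cycloadduct F7, triethoxy[3,4,5-tribromo-2-(4-bromo-2-iodophenoxy)phenyl]silane F8. Tamao oxidation (H2O2, KF, KHCO3, THF/MeOH) then converts C–Si into C–OH and gives 16.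

3. Step 9. Hydrogen may migrate instead of the aryl group in the Criegee intermediate, the hindered electron-poor aldehyde may oxidise slowly, and the peracid may attack iodine. Fallback: the ring-A oxygen is brought in as a methyl ether by metal-free arylation, so no oxidant meets the iodide. It sets out from 16 and comes back at 20. Commercial 2,4-dibromo-6-methoxyaniline is diazotised to 2,4-dibromo-6-methoxybenzenediazonium hydrogensulfate F9 and quenched with KI to give 1,5-dibromo-2-iodo-3-methoxybenzene F10. Oxidation with mCPBA/TsOH and coupling with 1,3,5-trimethoxybenzene give (2,4-dibromo-6-methoxyphenyl)(2,4,6-trimethoxyphenyl)iodonium tosylate F11. O-Arylation of the phenoxide of 16 (t-BuOK, toluene/MeCN, 50 °C) should transfer the hindered, electron-poor aryl group and leave the trimethoxyphenyl group on iodine, giving 1,2,3-tribromo-4-(4-bromo-2-iodophenoxy)-5-(2,4-dibromo-6-methoxyphenoxy)benzene F12. BBr3 demethylation gives 20.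

Further compounds
F1 | step 6 | 4,5,6-tribromo-2-methoxyphenol | COc1cc(Br)c(Br)c(Br)c1O
F2 | step 6 | 1,2,3-tribromo-4-(4-bromo-2-nitrophenoxy)-5-methoxybenzene | COc1cc(Br)c(Br)c(Br)c1Oc1ccc(Br)cc1[N+](=O)[O-]
F3 | step 6 | 5-bromo-2-(2,3,4-tribromo-6-methoxyphenoxy)aniline | COc1cc(Br)c(Br)c(Br)c1Oc1ccc(Br)cc1N
F4 | step 6 | 5-bromo-2-(2,3,4-tribromo-6-methoxyphenoxy)benzenediazonium hydrogensulfate | COc1cc(Br)c(Br)c(Br)c1Oc1ccc(Br)cc1[N+]#N.OS(=O)(=O)[O-]
F5 | step 6 | 1,2,3-tribromo-4-(4-bromo-2-iodophenoxy)-5-methoxybenzene | COc1cc(Br)c(Br)c(Br)c1Oc1ccc(Br)cc1I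
F6 | step 5 | triethoxy[(4-bromo-2-iodophenoxy)ethynyl]silane | CCO[Si](OCC)(OCC)C#COc1ccc(Br)cc1I
F7 | step 5 | 1,5,6-tribromo-2-(4-bromo-2-iodophenoxy)-3-(triethoxysilyl)-7-thiabicyclo[2.2.1]hepta-2,5-diene 7,7-dioxide (racemic) | O=S1(=O)C2(Br)C(Oc3ccc(Br)cc3I)=C([Si](OCC)(OCC)OCC)C1C(Br)=C2Br
F8 | step 5 | triethoxy[3,4,5-tribromo-2-(4-bromo-2-iodophenoxy)phenyl]silane | CCO[Si](OCC)(OCC)c1cc(Br)c(Br)c(Br)c1Oc1ccc(Br)cc1I
F9 | step 9 | 2,4-dibromo-6-methoxybenzenediazonium hydrogensulfate | COc1cc(Br)cc(Br)c1[N+]#N.OS(=O)(=O)[O-]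
F10 | step 9 | 1,5-dibromo-2-iodo-3-methoxybenzene | COc1cc(Br)cc(Br)c1I
F11 | step 9 | (2,4-dibromo-6-methoxyphenyl)(2,4,6-trimethoxyphenyl)iodonium 4-methylbenzenesulfonate | COc1cc(Br)cc(Br)c1[I+]c1c(OC)cc(OC)cc1OC.Cc1ccc(S(=O)(=O)[O-])cc1
F12 | step 9 | 1,2,3-tribromo-4-(4-bromo-2-iodophenoxy)-5-(2,4-dibromo-6-methoxyphenoxy)benzene | COc1cc(Br)cc(Br)c1Oc1cc(Br)c(Br)c(Br)c1Oc1ccc(Br)cc1I
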